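The data were computed with constants of no real substance, noise included.

Start at the ramp.

the same everywhere: L 20 mM

| charge | G | remark |
|---|---|---|
| spring | 0.10 mM | run made earlier |
| dusk | 0.40 mM | run made earlier |
| flask | 0.20 mM |  |

| spring: time / h | spring: Z / % | dusk: time / h | dusk: Z / % |
|---|---|---|---|
| 3.00 | 2.3 | 5.00 | 15.8 |
| 4.00 | 0.7 | 10.0 | 46.2 |
| 6.00 | 5.3 | 15.0 | 73.5 |
| 10.0 | 12.2 | 20.0 | 91.1 |
| 15.0 | 23.1 | 25.0 | 96.6 |
| 25.0 | 42.4 | 30.0 | 99.1 |
| 40.0 | 69.4 | 40.0 | 100.4 |

(each reading ± 1 percentage point)

1. factor on the rate of making Z when 5.0% of the L are converted if G is charged twice over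
2. factor on the rate when 5.0% of the L are converted if G is charged at 2.0 mM instead

Take the candidate steps as a round fed by G → E. Suppose [E] grows in step with time at first. Then the rate grows with it, and conversion grows with the square of time: an induction period. So take the root of the [Z] made per [G] charged, and divide it by the time. The spring reading at 6.00 h gives 0.543 h⁻¹, the ramp constant. The dusk reading at 5.00 h gives 0.562 h⁻¹. These are two runs, and each reading carries 1 percentage point.

Way one. On a ramp the rate is twice the conversion over the time, and the time falls with the root of [G]. So the factors are 1.41 and 3.16. In the flask the ramp reaches 5.0% at 4.12 h, with a rate of 0.485 mM h⁻¹.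

Way two. Read the spring slope from 15.0 h to 25.0 h as a plateau, 3.86 h⁻¹ of [Z] per [G] charged. Plateau over twice the squared ramp constant gives a rise time of 6.55 h. Let the rate climb exponentially to the plateau, put the first times back, and go round once. The flask then reaches the mark at 4.63 h, double G at 3.16 h, and 2.0 mM at 1.35 h. The factors become 1.51 and 3.67.

The ways part, and the root cheats low: the flask has used 0.707 of a rise time, more than the 0.206 at 2.0 mM, yet the root treats both as pure ramp. I commit to way two.

The forecast says 1.5 and 3.5, holding that “G only sets how much catalyst is in the cycle”.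

    L + E → Q (k = 12.0 M⁻¹ min⁻¹)
    Q → J (k = 0.290 min⁻¹)
    J → E + Z (k = 0.230 min⁻¹)
    G → E (k = 0.00270 min⁻¹)

The flask gives 1.48 and 3.35, the second between the root and my 3.67. At 3.00 h the flask still holds 61.5% of its catalyst as G, outside the round. Use the ramp constant 0.543 h⁻¹ again: for the flask it gave 4.12 h against 3.83 h found, and 0.485 mM h⁻¹ against 0.450 mM h⁻¹. At 2.0 mM it gives 1.53 mM h⁻¹, against 1.51 mM h⁻¹ from the factor found.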